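## The problem

CNP0270681.0 is an achiral phlorotannin: six benzene rings in a linear chain, joined only by five diaryl ether oxygens and carrying fifteen free phenolic hydroxyls, so there is no stereocentre to set or to relay. The rings are lettered A to F from the 2,4,6-trihydroxyphenyl end, and each ring is numbered from the carbon that bears the ether oxygen on its ring A side (ring A from its single ether carbon). Rings B, D and E are then 3,5-dihydroxy-1,4-dioxygenated, ring C carries ether oxygens at C1 (to ring B) and C2 (to ring D) beside hydroxyls at C3, C4 and C5, and ring F is 3,4,5-trihydroxyphenyl. Every ether oxygen sits on a carbon flanked by two oxygenated carbons on one ring (A C1, B C4, C C2, D C4, E C4) and on a carbon with free ortho positions on the other, except at ring C C1, which has one oxygenated neighbour. Each ether is therefore a union of two electron-rich partners, one of them hindered, and ring C with its two adjacent aryloxy groups is the most crowded point. The free polyphenol, with pyrogallol units in rings C and F, is oxidised readily by air and base, so all fifteen hydroxyls have to stay masked until the last step, and that step must cleave the masks without touching a diaryl ether. The feature that invites a ring synthesis is ring F: it is 1,3,4,5-tetraoxygenated with hydrogens at C2 and C6, and its C1 oxygen is the doubly flanked C4 oxygen of ring E. C1 and C2 can therefore come from an ethynyl ether of that oxygen and C3 to C6, with three contiguous oxygens, from a squarate-derived cyclobutenone, so that this ether is made at an sp carbon and ring F is closed around it.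

## Retrosynthesis

The fifteen O–H bonds of target 33 are traced back to O–methyl bonds in the pentadecamethyl ether 32. Methyl is the smallest mask, survives organolithium, copper catalysis, base and hydrogenolysis, and leaves benzyl and methoxymethyl free to serve as temporary handles. The price is a final cleavage of fifteen ethers, which is asked of BBr3.

Ether 32 is cut at the bond between the ring D C4 oxygen and ring E C1, giving the four-ring phenol 31 and the two-ring bromide 19. This cut divides the chain 4 + 2 and leaves the oxygen on the flanked carbon of ring D, so the forward step is a copper-catalysed coupling of a hindered phenol with an unhindered aryl bromide, the polarity with the best precedent. The neighbouring ether between rings E and F is not cut at an aryl–oxygen bond but is carried intact into the ring synthesis below.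

Bromide 19 is simplified by functional group change to the phenol 17, in which the three ring F oxygens are a free hydroxyl, a silyl ether and a methyl ether. Ring F of 17 is then cut at C2–C3 and C1–C6, giving the aryl ethynyl ether 7 and the cyclobutenone 12. This is the central disconnection: the alkyne supplies C1 and C2, the cyclobutenone supplies C3 to C6 with all three oxygens, and the hindered ether has been made beforehand at an sp carbon. A direct aryl–oxygen cut of this ether is shorter on paper and is kept as the fallback. The ring synthesis is preferred as the plan because it removes one of the five couplings between electron-rich partners and fixes the 1,3,4,5-oxygen pattern by mechanism. Bromine is chosen as the ring E C1 substituent in 7: it is a spectator in the benzannulation and makes 17 two operations away from a coupling-ready fragment with no protecting group on ring E. The forward reaction must be regioselective in the ketene–alkyne addition and must tolerate an aryl bromide.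

The ynol ether 7 is cut at the alkyne C–H and the vinylic chlorines back to the (E)-1,2-dichlorovinyl ether 4, and 4 at its O–C(sp2) bond to 4-bromo-2,6-dimethoxyphenol 1 and trichloroethylene 2. Both are bulk chemicals. The forward steps ask a hindered phenoxide to add to dichloroacetylene 3, and then ask n-BuLi to effect elimination and chlorine–lithium exchange faster than bromine–lithium exchange.

Cyclobutenone 12 is the silyl ether of the hydroxycyclobutenone 11, which comes from the cyclobutenedione 10 by reduction of one carbonyl. Dione 10 comes from dimethyl squarate 8 by reduction and loss of methanol through 9. All four ring carbons and two of the oxygens are present in 8, and what is asked is twice a selective 1,2-hydride addition.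

Phenol 31 is the debenzylated form of 30, which is cut between the ring C C2 oxygen and ring D C1 into the three-ring phenol 29 and the bromide 20. The oxygen again stays on the flanked carbon and the bromide is unhindered. This is preferred to making the ring C/ring D ether first, which would leave the doubly hindered ring B/ring C coupling for a later, larger substrate.

Phenol 29 is the deprotected form of the methoxymethyl ether 28, cut between the ring B C4 oxygen and ring C C1 into phenol 23 and iodide 27. This is the one coupling in which both partners are hindered, so it is placed early, on small compounds, and given an iodide. Iodide 27 comes from the methoxymethyl ether 25 of 2,3,4-trimethoxyphenol 24 by directed ortho-metalation, which sets the ring C substitution pattern without any question of regiochemistry.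

Phenol 23 is the debenzylated form of 22, which is cut between the ring A C1 oxygen and ring B C1 into 2,4,6-trimethoxyphenol 21 and bromide 20. Bromide 20 is the benzyl ether of 1, so one commercial bromophenol supplies rings B, D and E.

## Roads not taken

Alternative 1: The cut removes three hydroxyl oxygens (ring A C4, ring C C4, ring F C4), which are traced to formyl groups in the hexaaryl trialdehyde A2. In the forward direction a peracid converts the three aldehydes by Dakin oxidation into formates, whose hydrolysis gives the triphenol A1, and demethylation follows. Its merit is that each formyl group would activate the carbon para to it (ring A C1, ring C C1, ring F C1) for fluoride displacement, so three of the five ethers could be made without copper, and three oxygens are installed in one operation. Its weak points are that it forms no ring and no skeletal bond, that rings B, D and E offer no position for an activating formyl group, and that the oxidation is performed on the assembled electron-rich chain. The phenols freed on rings C and F are 4-aryloxy-2,6-dimethoxyphenols, which a peracid can take on to quinones with loss of the aryloxy group, that is, with scission of the chain. In late-stage economy and in avoiding copper for three ethers this road is at least as good as the chosen one. The chosen plan sets against it that every oxygen is already in place in the building blocks, that no oxidant ever meets the hexamer, and that its risk is taken on a two-ring fragment.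

Alternative 2: The cut is within ring C, between the phenol carbon C1 and C6, and leads to the 4-(1-ethoxyethenyl)cyclobutenone A4, itself derived from squarate 8. On heating, A4 opens to a vinylketene whose ketene carbon bonds to the terminal alkene carbon, closing ring C as the phenol A3 with all five oxygens in place and ring D already attached at C2. Its merit is real: it addresses the most crowded ring, makes the flanked ring C/ring D ether at a squarate carbon, and delivers the C1 hydroxyl free and distinct. On the question of where a ring synthesis pays most, this alternative has the better case, since in the chosen plan ring C is bought and its two ethers are the hardest couplings (steps 13 and 15). Against it, the free hydroxyl of A3 must then be joined to the flanked C4 of ring B, which is the unfavourable polarity (unhindered phenol, doubly ortho-substituted halide). The squarate must also carry an aryloxy group through an alkenyllithium addition, where aryloxide is a better leaving group than methoxide. The chosen plan offers simpler partners, a regiochemistry that follows from alkyne polarisation, and couplings that all have the hindered partner as the phenol.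

Alternative 3: The cut is at C2–C3 and C5–C6 of ring A and leads to the aryloxymalonate A6 and dimethyl 3-oxopentanedioate A7. Under alkoxide base the two methylene carbons of A7 acylate in turn on the two ester carbons of A6 (double Claisen condensation), closing ring A as the trihydroxy diester A5. Its merits are cheap, robust reagents and a flanked ether made at an sp3 carbon; in sturdiness of the partners it is better than an ynol ether and a cyclobutenone. Its weak points are two surplus ester carbons that must be removed by hydrolysis and decarboxylation, three free hydroxyls that must be methylated before any copper coupling, and a malonate whose acidic C–H is deprotonated first and so deactivates its own esters. Ring A is also the simplest ring and is available as phenol 21. Both plans build a terminal ring around a preformed ether. The chosen one is traceless (the six ring F carbons and no others) and delivers the oxygens at their final oxidation level.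

Key step: step 6

Assumption: 4-bromo-2,6-dimethoxyphenol 1, 2,4,6-trimethoxyphenol 21 and 2,3,4-trimethoxyphenol 24 are taken as purchasable catalogue phenols.

## Route

Step 1
Reactants: 1 4-bromo-2,6-dimethoxyphenol; 2 trichloroethylene
Product: 4 5-bromo-2-{[(E)-1,2-dichloroethenyl]oxy}-1,3-dimethoxybenzene, via dichloroacetylene 3 (not isolated)
Conditions: K2CO3, DMF, 70 °C
Reagents that add atoms: none
Why: Trichloroethylene loses HCl to dichloroacetylene 3 under carbonate and the phenoxide of 1 adds to it with anti protonation, the established route to (E)-1,2-dichlorovinyl aryl ethers; a phenoxide flanked by two methoxy groups meets no steric barrier at an sp carbon.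

Step 2
Reactants: 4 5-bromo-2-{[(E)-1,2-dichloroethenyl]oxy}-1,3-dimethoxybenzene
Product: 7 5-bromo-2-(ethynyloxy)-1,3-dimethoxybenzene, via chloroethynyl ether 5 (not isolated), via lithium acetylide 6 (not isolated)
Conditions: n-BuLi (2.2 equiv), Et2O, −78 → −40 °C; MeOH, −78 °C
Reagents that add atoms: none
Why: Known conversion of 1,2-dichlorovinyl ethers into ynol ethers: vinylic deprotonation and loss of LiCl give 5, chlorine–lithium exchange gives 6, and methanol protonates it; in diethyl ether at −78 °C n-BuLi exchanges only slowly with an electron-rich aryl bromide, so the ring E bromine should survive.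

Step 3
Reactants: 8 dimethyl squarate
Product: 10 3-methoxycyclobut-3-ene-1,2-dione, via hydroxycyclobutenone 9 (not isolated)
Conditions: LiAlH(OtBu)3, THF, −78 °C; aq. HCl work-up; then conc. HCl (cat.), CH2Cl2, rt
Reagents that add atoms: none
Why: 1,2-Reduction of one squarate carbonyl by the bulky hydride, then acid-promoted loss of methanol from 9 with allylic transposition, the standard passage from a dialkyl squarate to a 3-alkoxycyclobutenedione.

Step 4
Reactants: 10 3-methoxycyclobut-3-ene-1,2-dione
Product: 11 4-hydroxy-3-methoxycyclobut-2-en-1-one (racemic)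
Conditions: LiAlH(OtBu)3 (1.0 equiv), THF, −78 °C
Reagents that add atoms: none
Why: Chemoselective 1,2-reduction: one carbonyl of 10 is a vinylogous ester and is deactivated, so hydride adds to the other, next to the methoxy-bearing carbon, as carbon nucleophiles do with 3-alkoxycyclobutenediones; the new stereocentre is racemic and is destroyed in step 6.

Step 5
Reactants: 11 4-hydroxy-3-methoxycyclobut-2-en-1-one
Product: 12 4-[(tert-butyldimethylsilyl)oxy]-3-methoxycyclobut-2-en-1-one (racemic)
Conditions: TBSCl, imidazole, CH2Cl2, 0 °C → rt
Reagents that add atoms: tert-butyldimethylsilyl chloride, CC(C)(C)[Si](C)(C)Cl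
Why: Silylation of a secondary alcohol under near-neutral conditions, chosen because the strained β-methoxy enone does not tolerate strong base.

Step 6
Reactants: 7 5-bromo-2-(ethynyloxy)-1,3-dimethoxybenzene; 12 4-[(tert-butyldimethylsilyl)oxy]-3-methoxycyclobut-2-en-1-one
Product: 17 5-(4-bromo-2,6-dimethoxyphenoxy)-2-[(tert-butyldimethylsilyl)oxy]-3-methoxyphenol, via vinylketene 13 (not isolated), via 4-vinylcyclobutenone 14 (not isolated), via dienylketene 15 (not isolated), via cyclohexadienone 16 (not isolated)
Conditions: 12 (1.3 equiv), toluene, 80 °C then 110 °C, argon, sealed tube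
Reagents that add atoms: none
Why: This is a Danheiser benzannulation of a cyclobutenone with a heteroatom-substituted alkyne, the closest known cases being alkoxy- and silyloxyacetylenes. Heating opens 12 by conrotatory 4π cleavage, the silyloxy group turning outward, to vinylketene 13. The ketene C=C of 13 adds across the alkyne of 7 in a [2+2] cycloaddition in which the nucleophilic terminal alkyne carbon bonds to the ketene carbonyl carbon, giving 14; this polarity match is the selectivity the step needs, and it places the aryloxy carbon meta to the future hydroxyl. Cyclobutenone 14 reopens (4π) to dienylketene 15, and the isomer with the ketene and enol ether termini cis across the central double bond closes ring F by 6π electrocyclisation to 16, which tautomerises to phenol 17. The net new skeletal bonds are C2–C3 and C1–C6 of ring F; the stereocentres of 12, 14 and 16 are transient and none remains. The aryl bromide, the flanking methoxy groups and the silyl ether are spectators at these temperatures, and an aryl ethynyl ether, unlike an alkyl one, has no β-hydrogen for retro-ene loss of ketene.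

Step 7
Reactants: 17 5-(4-bromo-2,6-dimethoxyphenoxy)-2-[(tert-butyldimethylsilyl)oxy]-3-methoxyphenol
Product: 19 5-(4-bromo-2,6-dimethoxyphenoxy)-1,2,3-trimethoxybenzene, via catechol 18 (not isolated)
Conditions: n-Bu4NF (1.1 equiv), THF, 0 °C, argon; then MeI (excess), K2CO3, DMF, rt
Reagents that add atoms: iodomethane, CI
Why: Fluoride cleaves the aryl silyl ether to catechol 18, which is methylated at both oxygens in the same flask (Williamson ether synthesis) before it can oxidise; the aryl bromide is inert.

Step 8
Reactants: 1 4-bromo-2,6-dimethoxyphenol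
Product: 20 2-(benzyloxy)-5-bromo-1,3-dimethoxybenzene
Conditions: BnBr, K2CO3, DMF, rt
Reagents that add atoms: benzyl bromide, BrCc1ccccc1
Why: Williamson benzylation; the benzyl ether masks the flanked oxygen that is to become the next nucleophile and is removable without touching methyl ethers.

Step 9
Reactants: 21 2,4,6-trimethoxyphenol; 20 2-(benzyloxy)-5-bromo-1,3-dimethoxybenzene
Product: 22 2-(benzyloxy)-1,3-dimethoxy-5-(2,4,6-trimethoxyphenoxy)benzene
Conditions: CuI (10 mol %), picolinic acid (20 mol %), K3PO4, DMSO, 90 °C, argon
Reagents that add atoms: none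
Why: Ullmann ether synthesis with the CuI/picolinic acid system, which is reported for phenols bearing two ortho substituents; the bromide has both ortho positions free and argon keeps the electron-rich phenoxide from oxidising.

Step 10
Reactants: 22 2-(benzyloxy)-1,3-dimethoxy-5-(2,4,6-trimethoxyphenoxy)benzene
Product: 23 2,6-dimethoxy-4-(2,4,6-trimethoxyphenoxy)phenol
Conditions: H2 (1 atm), 10% Pd/C, EtOAc/MeOH, rt
Reagents that add atoms: none
Why: Hydrogenolysis of the benzyl ether; no halogen is present and diaryl and methyl ethers are inert.

Step 11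
Reactants: 24 2,3,4-trimethoxyphenol
Product: 25 1,2,3-trimethoxy-4-(methoxymethoxy)benzene
Conditions: MOMCl, i-Pr2NEt, CH2Cl2, 0 °C → rt
Reagents that add atoms: chloromethyl methyl ether, COCCl
Why: Acetal protection of the phenol; the methoxymethyl group is the directing group for step 12 and is later removed by acid, orthogonally to benzyl.

Step 12
Reactants: 25 1,2,3-trimethoxy-4-(methoxymethoxy)benzene
Product: 27 1-iodo-3,4,5-trimethoxy-2-(methoxymethoxy)benzene, via aryllithium 26 (not isolated)
Conditions: n-BuLi, THF, 0 °C; then I2, −78 °C → rt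
Reagents that add atoms: iodine, II
Why: Directed ortho-metalation: the chelating acetal oxygen outranks methoxy as a director, so lithiation occurs at the only position ortho to it, and iodine quenches aryllithium 26 at what becomes ring C C1.

Step 13
Reactants: 23 2,6-dimethoxy-4-(2,4,6-trimethoxyphenoxy)phenol; 27 1-iodo-3,4,5-trimethoxy-2-(methoxymethoxy)benzene
Product: 28 1-[2,6-dimethoxy-4-(2,4,6-trimethoxyphenoxy)phenoxy]-3,4,5-trimethoxy-2-(methoxymethoxy)benzene
Conditions: CuI (20 mol %), picolinic acid (40 mol %), K3PO4, DMSO, 100 °C, argon
Reagents that add atoms: none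
Why: Ullmann ether synthesis; the same catalyst system is reported to join doubly ortho-substituted phenols to ortho-substituted aryl iodides, an iodide is used because this is the one coupling with both partners hindered, and the acetal is stable to phosphate base.

Step 14
Reactants: 28 1-[2,6-dimethoxy-4-(2,4,6-trimethoxyphenoxy)phenoxy]-3,4,5-trimethoxy-2-(methoxymethoxy)benzene
Product: 29 6-[2,6-dimethoxy-4-(2,4,6-trimethoxyphenoxy)phenoxy]-2,3,4-trimethoxyphenol
Conditions: conc. HCl (cat.), MeOH, 50 °C
Reagents that add atoms: none
Why: Acid-catalysed acetal exchange frees the ring C C2 hydroxyl; aryl methyl and diaryl ethers are untouched.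

Step 15
Reactants: 29 6-[2,6-dimethoxy-4-(2,4,6-trimethoxyphenoxy)phenoxy]-2,3,4-trimethoxyphenol; 20 2-(benzyloxy)-5-bromo-1,3-dimethoxybenzene
Product: 30 2-(benzyloxy)-5-{6-[2,6-dimethoxy-4-(2,4,6-trimethoxyphenoxy)phenoxy]-2,3,4-trimethoxyphenoxy}-1,3-dimethoxybenzene
Conditions: CuI (20 mol %), picolinic acid (40 mol %), K3PO4, DMSO, 100 °C, argon
Reagents that add atoms: none
Why: Ullmann ether synthesis of the hindered-phenol/unhindered-bromide kind, as in step 9; the phenol is flanked by an aryloxy and a methoxy group but the bromide is open on both sides.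

Step 16
Reactants: 30 2-(benzyloxy)-5-{6-[2,6-dimethoxy-4-(2,4,6-trimethoxyphenoxy)phenoxy]-2,3,4-trimethoxyphenoxy}-1,3-dimethoxybenzene
Product: 31 4-{6-[2,6-dimethoxy-4-(2,4,6-trimethoxyphenoxy)phenoxy]-2,3,4-trimethoxyphenoxy}-2,6-dimethoxyphenol
Conditions: H2 (1 atm), 10% Pd/C, EtOAc/MeOH, rt
Reagents that add atoms: none
Why: Hydrogenolysis of the benzyl ether, as in step 10, frees the flanked ring D C4 hydroxyl.

Step 17
Reactants: 31 4-{6-[2,6-dimethoxy-4-(2,4,6-trimethoxyphenoxy)phenoxy]-2,3,4-trimethoxyphenoxy}-2,6-dimethoxyphenol; 19 5-(4-bromo-2,6-dimethoxyphenoxy)-1,2,3-trimethoxybenzene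
Product: 32 5-[2,6-dimethoxy-4-(2,4,6-trimethoxyphenoxy)phenoxy]-4-{3,5-dimethoxy-4-[3,5-dimethoxy-4-(3,4,5-trimethoxyphenoxy)phenoxy]phenoxy}-1,2,3-trimethoxybenzene
Conditions: CuI (20 mol %), picolinic acid (40 mol %), K3PO4, DMSO, 110 °C, argon
Reagents that add atoms: none
Why: Ullmann ether synthesis joining the four-ring phenol to the two-ring bromide; the phenol is of the 2,6-dimethoxy type already used in steps 9 and 13 and the bromide carbon (ring E C1) has both ortho positions free.

Step 18
Reactants: 32 pentadeca-O-methyl ether of the target
Product: 33 5-[2,6-dihydroxy-4-(2,4,6-trihydroxyphenoxy)phenoxy]-4-{3,5-dihydroxy-4-[3,5-dihydroxy-4-(3,4,5-trihydroxyphenoxy)phenoxy]phenoxy}benzene-1,2,3-triol (CNP0270681.0)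
Conditions: BBr3 (30 equiv), CH2Cl2, −78 °C → rt; then MeOH/H2O, 0 °C, argon
Reagents that add atoms: none
Why: Lewis acid cleavage of aryl methyl ethers by BBr3 attacks the methyl carbon, so the diaryl ether C–O bonds, which offer no such carbon, should be retained; work-up under argon protects the pyrogallol rings.

## Compound list

1 | 4-bromo-2,6-dimethoxyphenol | COc1cc(Br)cc(OC)c1O | starting material
2 | trichloroethylene | ClC=C(Cl)Cl | starting material
3 | dichloroacetylene (formed in situ) | ClC#CCl | intermediate
4 | 5-bromo-2-{[(E)-1,2-dichloroethenyl]oxy}-1,3-dimethoxybenzene | COc1cc(Br)cc(OC)c1O/C(Cl)=C\Cl | intermediate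
5 | 5-bromo-2-[(chloroethynyl)oxy]-1,3-dimethoxybenzene (formed in situ) | ClC#COc1c(OC)cc(Br)cc1OC | intermediate
6 | lithium [(4-bromo-2,6-dimethoxyphenoxy)ethynide] (formed in situ) | [Li]C#COc1c(OC)cc(Br)cc1OC | intermediate
7 | 5-bromo-2-(ethynyloxy)-1,3-dimethoxybenzene | C#COc1c(OC)cc(Br)cc1OC | intermediate
8 | dimethyl squarate (3,4-dimethoxycyclobut-3-ene-1,2-dione) | COC1=C(OC)C(=O)C1=O | starting material
9 | 4-hydroxy-2,3-dimethoxycyclobut-2-en-1-one (racemic, not purified) | COC1=C(OC)C(O)C1=O | intermediate
10 | 3-methoxycyclobut-3-ene-1,2-dione | COC1=CC(=O)C1=O | intermediate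
11 | 4-hydroxy-3-methoxycyclobut-2-en-1-one (racemic) | COC1=CC(=O)C1O | intermediate
12 | 4-[(tert-butyldimethylsilyl)oxy]-3-methoxycyclobut-2-en-1-one (racemic) | COC1=CC(=O)C1O[Si](C)(C)C(C)(C)C | intermediate
13 | (3Z)-4-[(tert-butyldimethylsilyl)oxy]-3-methoxybuta-1,3-dien-1-one (formed in situ) | O=C=C/C(OC)=C/O[Si](C)(C)C(C)(C)C | intermediate
14 | 3-(4-bromo-2,6-dimethoxyphenoxy)-4-{(Z)-2-[(tert-butyldimethylsilyl)oxy]-1-methoxyethenyl}cyclobut-2-en-1-one (racemic, formed in situ) | O=C1C=C(Oc2c(OC)cc(Br)cc2OC)C1/C(OC)=C/O[Si](C)(C)C(C)(C)C | intermediate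
15 | (3E,5Z)-3-(4-bromo-2,6-dimethoxyphenoxy)-6-[(tert-butyldimethylsilyl)oxy]-5-methoxyhexa-1,3,5-trien-1-one (formed in situ) | O=C=C/C(Oc1c(OC)cc(Br)cc1OC)=C\C(OC)=C\O[Si](C)(C)C(C)(C)C | intermediate
16 | 3-(4-bromo-2,6-dimethoxyphenoxy)-6-[(tert-butyldimethylsilyl)oxy]-5-methoxycyclohexa-2,4-dien-1-one (racemic, formed in situ) | O=C1C=C(Oc2c(OC)cc(Br)cc2OC)C=C(OC)C1O[Si](C)(C)C(C)(C)C | intermediate
17 | 5-(4-bromo-2,6-dimethoxyphenoxy)-2-[(tert-butyldimethylsilyl)oxy]-3-methoxyphenol | COc1cc(Oc2c(OC)cc(Br)cc2OC)cc(O)c1O[Si](C)(C)C(C)(C)C | intermediate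
18 | 5-(4-bromo-2,6-dimethoxyphenoxy)-3-methoxybenzene-1,2-diol (formed in situ) | COc1cc(Oc2c(OC)cc(Br)cc2OC)cc(O)c1O | intermediate
19 | 5-(4-bromo-2,6-dimethoxyphenoxy)-1,2,3-trimethoxybenzene | COc1cc(Oc2c(OC)cc(Br)cc2OC)cc(OC)c1OC | intermediate
20 | 2-(benzyloxy)-5-bromo-1,3-dimethoxybenzene | COc1cc(Br)cc(OC)c1OCc1ccccc1 | intermediate
21 | 2,4,6-trimethoxyphenol | COc1cc(OC)c(O)c(OC)c1 | starting material
22 | 2-(benzyloxy)-1,3-dimethoxy-5-(2,4,6-trimethoxyphenoxy)benzene | COc1cc(OC)c(Oc2cc(OC)c(OCc3ccccc3)c(OC)c2)c(OC)c1 | intermediate
23 | 2,6-dimethoxy-4-(2,4,6-trimethoxyphenoxy)phenol | COc1cc(OC)c(Oc2cc(OC)c(O)c(OC)c2)c(OC)c1 | intermediate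
24 | 2,3,4-trimethoxyphenol | COc1ccc(O)c(OC)c1OC | starting material
25 | 1,2,3-trimethoxy-4-(methoxymethoxy)benzene | COCOc1ccc(OC)c(OC)c1OC | intermediate
26 | [3,4,5-trimethoxy-2-(methoxymethoxy)phenyl]lithium (formed in situ) | COCOc1c([Li])cc(OC)c(OC)c1OC | intermediate
27 | 1-iodo-3,4,5-trimethoxy-2-(methoxymethoxy)benzene | COCOc1c(I)cc(OC)c(OC)c1OC | intermediate
28 | 1-[2,6-dimethoxy-4-(2,4,6-trimethoxyphenoxy)phenoxy]-3,4,5-trimethoxy-2-(methoxymethoxy)benzene | COc1cc(OC)c(Oc2cc(OC)c(Oc3cc(OC)c(OC)c(OC)c3OCOC)c(OC)c2)c(OC)c1 | intermediate
29 | 6-[2,6-dimethoxy-4-(2,4,6-trimethoxyphenoxy)phenoxy]-2,3,4-trimethoxyphenol | COc1cc(OC)c(Oc2cc(OC)c(Oc3cc(OC)c(OC)c(OC)c3O)c(OC)c2)c(OC)c1 | intermediate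
30 | 2-(benzyloxy)-5-{6-[2,6-dimethoxy-4-(2,4,6-trimethoxyphenoxy)phenoxy]-2,3,4-trimethoxyphenoxy}-1,3-dimethoxybenzene | COc1cc(OC)c(Oc2cc(OC)c(Oc3cc(OC)c(OC)c(OC)c3Oc3cc(OC)c(OCc4ccccc4)c(OC)c3)c(OC)c2)c(OC)c1 | intermediate
31 | 4-{6-[2,6-dimethoxy-4-(2,4,6-trimethoxyphenoxy)phenoxy]-2,3,4-trimethoxyphenoxy}-2,6-dimethoxyphenol | COc1cc(OC)c(Oc2cc(OC)c(Oc3cc(OC)c(OC)c(OC)c3Oc3cc(OC)c(O)c(OC)c3)c(OC)c2)c(OC)c1 | intermediate
32 | 5-[2,6-dimethoxy-4-(2,4,6-trimethoxyphenoxy)phenoxy]-4-{3,5-dimethoxy-4-[3,5-dimethoxy-4-(3,4,5-trimethoxyphenoxy)phenoxy]phenoxy}-1,2,3-trimethoxybenzene (pentadeca-O-methyl ether of the target) | COc1cc(OC)c(Oc2cc(OC)c(Oc3cc(OC)c(OC)c(OC)c3Oc3cc(OC)c(Oc4cc(OC)c(Oc5cc(OC)c(OC)c(OC)c5)c(OC)c4)c(OC)c3)c(OC)c2)c(OC)c1 | intermediate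
33 | 5-[2,6-dihydroxy-4-(2,4,6-trihydroxyphenoxy)phenoxy]-4-{3,5-dihydroxy-4-[3,5-dihydroxy-4-(3,4,5-trihydroxyphenoxy)phenoxy]phenoxy}benzene-1,2,3-triol (CNP0270681.0) | Oc1cc(O)c(Oc2cc(O)c(Oc3cc(O)c(O)c(O)c3Oc3cc(O)c(Oc4cc(O)c(Oc5cc(O)c(O)c(O)c5)c(O)c4)c(O)c3)c(O)c2)c(O)c1 | target

## Step count and risks

Total: 18 steps. Longest linear sequence: 9 steps (steps 8, 9, 10, 13, 14, 15, 16, 17, 18, from phenol 1).

Step 6 (key step). The terminal aryl ethynyl ether may oligomerise, and the electron-rich vinylketene may dimerise, faster than the bimolecular [2+2] addition takes place. The product phenol may also be acylated by a second ketene. The fallback gives up ring construction for this one ether. It sets out from bromophenol 1 and uses a Chan–Lam coupling with commercial (3,4,5-trimethoxyphenyl)boronic acid (Cu(OAc)2, pyridine, 4 Å sieves, CH2Cl2, dry air, rt). This coupling is known to accept phenols with two ortho substituents and to leave aryl halides untouched. It returns to the route at 19 and makes no new compound (F0).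

Step 2. Bromine–lithium exchange on ring E may compete with vinylic deprotonation and chlorine–lithium exchange, with loss of the coupling handle. The fallback drives that exchange to completion and restores the bromine later.
- It sets out from 4: excess n-BuLi (3.5 equiv, THF, −78 → −40 °C; MeOH) should give 2-(ethynyloxy)-1,3-dimethoxybenzene F1.
- F1 is taken through the benzannulation with 12 to 2-[(tert-butyldimethylsilyl)oxy]-5-(2,6-dimethoxyphenoxy)-3-methoxyphenol F2.
- F2 is taken through the conditions of step 7 to 5-(2,6-dimethoxyphenoxy)-1,2,3-trimethoxybenzene F3.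
- Sterically controlled C–H borylation ([Ir(OMe)(cod)]2, 4,4'-di-tert-butyl-2,2'-bipyridine, B2pin2, THF, 80 °C) can only reach ring E C1, the one C–H with two free neighbours. It should give 2-[3,5-dimethoxy-4-(3,4,5-trimethoxyphenoxy)phenyl]-4,4,5,5-tetramethyl-1,3,2-dioxaborolane F4.
- Bromodeboronation with CuBr2 (MeOH/H2O, 80 °C) returns to the route at 19.

Step 13. C–O bond formation between the doubly flanked phenoxide and the ortho-substituted, electron-rich iodide may be slow. Protodeiodination and oxidative degradation of the phenoxide would then take over. The fallback sets out from 27: iodine–magnesium exchange (i-PrMgCl·LiCl, THF, −20 °C), B(OMe)3 and aqueous work-up give [3,4,5-trimethoxy-2-(methoxymethoxy)phenyl]boronic acid F5. A Chan–Lam coupling of F5 with 23 (Cu(OAc)2, pyridine, 4 Å sieves, CH2Cl2, dry air, rt) avoids oxidative addition into the hindered C–I bond and returns at 28.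

Step 17. Conversion may stay low in the union of two large electron-rich partners, because oxidative addition into a bromide para to an aryloxy group is slow and the phenoxide of 31 degrades meanwhile. The fallback repartitions the chain 3 + 3 so that the flanked phenol is a small molecule.
- It sets out from 19: bromine–lithium exchange (n-BuLi, THF, −78 °C) and B(Oi-Pr)3 give [3,5-dimethoxy-4-(3,4,5-trimethoxyphenoxy)phenyl]boronic acid F6.
- A Chan–Lam coupling of F6 with bromophenol 1 (Cu(OAc)2, pyridine, CH2Cl2, dry air) gives 5-[4-(4-bromo-2,6-dimethoxyphenoxy)-2,6-dimethoxyphenoxy]-1,2,3-trimethoxybenzene F7.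
- F7 is joined to phenol 29 under the conditions of step 15 and returns at 32.

Step 18. Cleavage of the fifteen methyl ethers may be incomplete, because boron chelates between neighbouring oxygens precipitate. The pyrogallol rings may also be oxidised by air during isolation. The fallback sets out from 32: after the BBr3 treatment and quench the crude polyphenol is acetylated (Ac2O, pyridine) to the pentadecaacetate F8. F8 is stable to air and can be purified by chromatography, and partly methylated material can be separated and resubjected. Acid-catalysed methanolysis (HCl in MeOH, rt, argon) then returns at 33.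

## Further compounds

F0 | step 6 | none | none
F1 | step 2 | 2-(ethynyloxy)-1,3-dimethoxybenzene | C#COc1c(OC)cccc1OC
F2 | step 2 | 2-[(tert-butyldimethylsilyl)oxy]-5-(2,6-dimethoxyphenoxy)-3-methoxyphenol | COc1cc(Oc2c(OC)cccc2OC)cc(O)c1O[Si](C)(C)C(C)(C)C
F3 | step 2 | 5-(2,6-dimethoxyphenoxy)-1,2,3-trimethoxybenzene | COc1cc(Oc2c(OC)cccc2OC)cc(OC)c1OC
F4 | step 2 | 2-[3,5-dimethoxy-4-(3,4,5-trimethoxyphenoxy)phenyl]-4,4,5,5-tetramethyl-1,3,2-dioxaborolane | COc1cc(Oc2c(OC)cc(B3OC(C)(C)C(C)(C)O3)cc2OC)cc(OC)c1OC
F5 | step 13 | [3,4,5-trimethoxy-2-(methoxymethoxy)phenyl]boronic acid | COCOc1c(B(O)O)cc(OC)c(OC)c1OC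
F6 | step 17 | [3,5-dimethoxy-4-(3,4,5-trimethoxyphenoxy)phenyl]boronic acid | COc1cc(Oc2c(OC)cc(B(O)O)cc2OC)cc(OC)c1OC
F7 | step 17 | 5-[4-(4-bromo-2,6-dimethoxyphenoxy)-2,6-dimethoxyphenoxy]-1,2,3-trimethoxybenzene | COc1cc(Oc2c(OC)cc(Oc3c(OC)cc(Br)cc3OC)cc2OC)cc(OC)c1OC
F8 | step 18 | pentadeca-O-acetate of the target | CC(=O)Oc1cc(OC(C)=O)c(Oc2cc(OC(C)=O)c(Oc3cc(OC(C)=O)c(OC(C)=O)c(OC(C)=O)c3Oc3cc(OC(C)=O)c(Oc4cc(OC(C)=O)c(Oc5cc(OC(C)=O)c(OC(C)=O)c(OC(C)=O)c5)c(OC(C)=O)c4)c(OC(C)=O)c3)c(OC(C)=O)c2)c(OC(C)=O)c1
A1 | alternative 1 | dodeca-O-methyl ether of the target with free hydroxyls at ring A C4, ring C C4 and ring F C4 | Oc1cc(OC)c(Oc2cc(OC)c(Oc3cc(OC)c(O)c(OC)c3Oc3cc(OC)c(Oc4cc(OC)c(Oc5cc(OC)c(O)c(OC)c5)c(OC)c4)c(OC)c3)c(OC)c2)c(OC)c1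
A2 | alternative 1 | hexaaryl ether trialdehyde (formyl in place of the three hydroxyls of A1) | O=Cc1cc(OC)c(Oc2cc(OC)c(Oc3cc(OC)c(C=O)c(OC)c3Oc3cc(OC)c(Oc4cc(OC)c(Oc5cc(OC)c(C=O)c(OC)c5)c(OC)c4)c(OC)c3)c(OC)c2)c(OC)c1
A3 | alternative 2 | 2-[4-(benzyloxy)-3,5-dimethoxyphenoxy]-5-ethoxy-3,4-dimethoxyphenol | CCOc1cc(O)c(Oc2cc(OC)c(OCc3ccccc3)c(OC)c2)c(OC)c1OC
A4 | alternative 2 | 2-[4-(benzyloxy)-3,5-dimethoxyphenoxy]-4-(1-ethoxyethenyl)-3,4-dimethoxycyclobut-2-en-1-one (racemic) | CCOC(=C)C1(OC)C(OC)=C(Oc2cc(OC)c(OCc3ccccc3)c(OC)c2)C1=O
A5 | alternative 3 | dimethyl 5-[4-(benzyloxy)-3,5-dimethoxyphenoxy]-2,4,6-trihydroxybenzene-1,3-dicarboxylate | COC(=O)c1c(O)c(C(=O)OC)c(O)c(Oc2cc(OC)c(OCc3ccccc3)c(OC)c2)c1O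
A6 | alternative 3 | dimethyl 2-[4-(benzyloxy)-3,5-dimethoxyphenoxy]propanedioate | COC(=O)C(Oc1cc(OC)c(OCc2ccccc2)c(OC)c1)C(=O)OC
A7 | alternative 3 | dimethyl 3-oxopentanedioate | COC(=O)CC(=O)CC(=O)OC
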